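The numbers in the tables were generated by integration on assumed constants, and the scatter is random.

The trap in repeating this run was the electrophile curve, which looked alike in red, green and amber although their free base differed, so I wanted a second number to watch.

common to all: gas 5.3 mM (held)

| run | electrophile | free base | remark | time |
|---|---|---|---|---|
| red | 0.066 M | 1 equiv (fed, over 25 s) | run made earlier; the fed solution adds 0.50 times the starting volume |  |
| green | 0.066 M | 2.2 equiv (fed, over 25 s) | run made earlier; the fed solution adds 0.50 times the starting volume |  |
| amber | 0.033 M | 1.5 equiv (fed, over 25 s) | run made earlier; the fed solution adds 0.50 times the starting volume |  |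
| flask | 0.066 M | 1.50 equiv (fed, over 25 s) | the fed solution adds 0.50 times the starting volume | 2.0 min |

| run | time / s | electrophile / % | target / % |
|---|---|---|---|
| red | 10.0 | 81.9 | 15.1 |
| red | 25.0 | 61.1 | 36.9 |
| red | 50.0 | 33.4 | 57.9 |
| red | 80.0 | 16.3 | 72.0 |
| green | 10.0 | 81.1 | 15.9 |
| green | 25.0 | 59.5 | 38.5 |
| green | 50.0 | 35.7 | 59.4 |
| green | 80.0 | 18.0 | 72.0 |
| amber | 10.0 | 82.3 | 17.6 |
| amber | 25.0 | 59.1 | 38.7 |
| amber | 50.0 | 32.9 | 61.9 |
| amber | 80.0 | 17.0 | 76.2 |

(readings scatter by 1 percentage point)

- amounts are per litre of the starting volume; all of the dose is in the solution fed
- at the start none of the gas is in solution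
- the earlier runs do not show how much of nucleophile is bound; that part of a forecast is a guess

* part of the electrophile that has reacted at 2.0 min
* share of the unused nucleophile that is free and not bound as protonated nucleophile, at 2.0 min

I took the settings in turn. At 80.0 s the electrophile read 16.3 % in red, 18.0 % in green and 17.0 % in amber, differences of 1.7 percentage points and 0.7 points against a scatter of 1 point. So the charges did not show clearly in these electrophile readings, and I reckoned conversion from the time. From red's last reading I took a pseudo-first-order constant of 0.0227 s⁻¹, which gave 93.4 % reacted in the flask at 2.0 min.

For binding I expected the equivalents to matter. I assumed that each electrophile reacted set free one acid and that free base took it up, and I used the base load L, the equivalents of electrophile reacted divided by the equivalents of free base left. For the flask L came to 1.65. From the readings at 80.0 s it was 5.13 in red and 0.594 in green, though their electrophile curves lay close together. If free base and nucleophile held acid equally, the free share would be one over one plus L, or 37.7 %. No reading shows binding, so this was a guess.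

The forecast gave 93 % reacted and 90 % free, well above my figure, reasoning “so little nucleophile can be protonated even then”.

    electrophile + target → side product (k = 0.0830 L mol⁻¹ s⁻¹)
    nucleophile + acid set free ⇌ protonated nucleophile, settled at all times (K = 38000 L mol⁻¹)
    gas ⇌ nucleophile, rate k3*(csat - [nucleophile]) (kL = 3.60 s⁻¹)
    electrophile + nucleophile → acid set free + target (k = 4.00 L mol⁻¹ s⁻¹)
    acid set free + free base ⇌ salt of the base, settled at all times (K = 34000 L mol⁻¹)

The flask gave 93.5 % reacted and 48.0 % free, with c(nucleophile) at 0.00528 M beside c(protonated nucleophile) at 0.00573 M. Weighting L by the ratio of the binding constants, 1.12, gives a free share of 35.1 % for this flask, below the 48.0 % it showed; its side product stood at 13.0 %, and the step to side product sets no acid free. With 3.80 equiv of free base, L falls to 0.326 and the same weighting gives 73.3 %, and that neighbour flask stood at 76.1 %.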